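## Structural features

The target is a single cyclohexene ring, numbered here C1(OAc)–C2=C3–C4(OH)–C5(OH)(C7H2OBz)–C6(OAc), with one exocyclic carbon, C7, that carries the benzoate. Four stereocentres (C4, C5, C6, C1) are contiguous on the saturated arc. C5 is a fully substituted carbinol whose oxygen is cis to the oxygens on C4 and C6, and the C1 acetate is trans to the C6 acetate (1S,4S,5S,6R in this numbering). Five oxygens must be told apart: two secondary acetates, a free allylic alcohol, a free tertiary alcohol and a primary benzoate. The molecule is fragile in three ways: the esters can migrate round the 1,2- and 1,3-diol array under base, the C1 and C4 oxygens are allylic, and any C5-carbonyl precursor can lose the C1 acetate by β-elimination and then aromatise. The real difficulty is the quaternary centre C5 with its one-carbon branch, set cis to both neighbours, together with the differentiation of the four ring oxygens. The feature exploited is hidden symmetry: once C5 is a carbonyl carbon, the remaining centres C1, C4 and C6 have the alternating (all-trans) pattern of a cyclohex-5-ene-1,2,3,4-tetrol whose C2 axis passes through the midpoints of C2=C3 and C5–C6. It is this ketone, and not the target with C7 merely deleted (there O5 is cis to O4 and O6), that maps onto the C2-symmetric series; C7 is then added to the C5 carbonyl from the face away from O4 and O6.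

## Logic of the disconnections

From 17 to 16: the O4–CH2Ar bond of an aryl-methyl ether is cut. It goes last because O4 must stay masked while C5 is oxidised and two oxiranes are opened. Nothing is gained in skeleton; the gain is that 16 has only the unreactive tertiary hydroxyl free. The forward step must remove the ether without acid or base, since 17 carries three migratable esters and two allylic C–O bonds.

From 16 to 14 and 15: the C7–O bond of the primary ester is cut. This merges the C5 carbinol and C7 into one three-membered ring and makes C7 the only unhindered electrophilic carbon. One ester and one free hydroxyl disappear. The forward step must deliver the carboxylate to C7 and not to C5, and must protonate the tertiary alkoxide before an acyl group can shift to it.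

From 14 to 11 and 13, the latter made in the flask from 12: the C5–C7 and C7–O5 bonds are cut. This is the strategic cut: it removes the quaternary stereocentre and the branch and leaves a ketone with the alternating pattern of a C2-symmetric precursor. The forward step must add C7 to one face of the C5 carbonyl, close the oxirane without enlarging the ring, and do so without base.

From 11 to 10: the C5 carbonyl is taken back to a secondary alcohol. Its configuration is irrelevant, which is what lets a trans-opened oxirane serve as its source. The forward step needs a base-free oxidant acting on the only free hydroxyl.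

From 10 to 8 and 9: the C4–O bond to the ether oxygen is cut, with O5 as the other end of a C4–C5 oxirane. The protecting group thus enters as the nucleophile, C4 is fixed by inversion and O5 is revealed alone, so no selective protection of a polyol is needed. The forward step must open at allylic C4 and not let the C6 acetate attack C5.

From 8 to 6 by way of 7: the C1–O bond to the acetate and the acyl–O6 bond are cut, with O6 as part of a second oxirane. In 6 the two oxiranes are exchanged by the C2 axis, so it does not matter which one opens. The demand is that opening stops after one oxirane and occurs at the allylic carbon.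

From 6 to 5: the O–C5 and O–C6 bonds of the oxiranes are cut to bromohydrins. All four stereocentres are thereby traced to an all-trans dibromodiol. The forward step needs each hydroxyl anti to its neighbouring bromine.

From 5 to 4 and 3: no skeletal bond is cut; the enantiomers are separated through the diester. The gain is access to a racemate. The demand is an enzyme that discriminates well at both carbinol centres; half of the material is the wrong enantiomer.

From 3 to 2 and 1: the C1–H and C4–H bonds (carbonyl reduction) and the two C–Br bonds (halogen addition to one double bond) are cut, ending at an achiral flat ring. The forward steps must give the trans-dibromide and then hydroxyls trans to the bromines.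

## Other disconnections considered

Alternative 1: The cut runs through C4–C5 and C2–C3, so the carbocycle is assembled from furfuryl benzoate A1 as the diene and 2-bromoacrolein A2 as a ketene equivalent. A chiral boron Lewis acid of the B-alkyl oxazaborolidinone class would bind the aldehyde of A2 and steer the [4+2] cycloaddition to the exo-formyl oxanorbornene A3, whose bridging oxygen is already O5 and whose benzoyloxymethyl branch is in place.
- In its favour: C5, its oxygen and C7 arrive in the first C–C bond-forming step. Absolute configuration comes from a catalyst, so no enantiomer is discarded; on this point it is better than the chosen plan, which loses half of the material in a resolution. It needs no diazomethane, also an advantage.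
- Against it here: the 2-substituted furan A1 must add with the bromoformyl carbon next to the substituted bridgehead, the benzoate carbonyl of A1 can compete with A2 for boron, and furan adducts such as A3 revert readily.
- Structure: the bicycle fits the later steps poorly. After the bromoformyl carbon of A3 is unmasked to a carbonyl at C4, the oxygen bridge must be opened by β-elimination to create C2=C3, the C4 carbonyl must be reduced cis to O5, and the C1=C6 alkene must become a trans-diacetate although the bicyclic frame delivers reagents to one (exo) face and hence cis adducts.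
- Comparison: a concerted, catalyst-controlled cycloaddition early stands against a substrate-controlled carbonyl addition late. In step count it is expected to be at best equal and more likely longer, because four of the five oxygens still need adjusting after A3.

Alternative 2: The cut is the C1–C2 bond; the ring is closed from the acyclic (Z)-iodoalkene aldehyde A4, a branched pentose-derived chain that already carries the C4,C5-acetonide, the C7 benzoate and the C6 silyl ether. CrCl2 with catalytic NiCl2 (Nozaki–Hiyama–Kishi conditions) would turn the C2–I bond of A4 into a carbon–chromium bond, and this carbon would add to the C1 aldehyde and give the cyclohexenol A5.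
- In its favour: C4, C5 and C6 come from the chiral pool, the cis C4/C5 diol is locked in a five-membered acetal, and the quaternary centre is fixed before the ring exists. The configuration at C5 is therefore certain, which is better than the chosen plan, where C5 depends on the facial preference of the key addition. All oxygens arrive differentiated, which equals the chosen plan.
- Against it here: the one stereocentre made in the ring closure, C1, must come out trans to O6 and nothing in A4 enforces that. Divalent chromium is needed in excess and is toxic. Making A4 (branching at C5, Z-selective iodo-olefination, oxidation-state changes) is a long linear sequence. The end game from A5 needs silyl-to-acetyl exchange at C6, acetylation at C1 and acidic acetonide removal beside three esters.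
- Comparison: a ring-forming carbonyl addition with an open question at C1 is weighed against a ring-preserving one with an open question at C5. The chosen plan (eleven steps, ring present from the first intermediate) is expected to be shorter.

Alternative 3: No ring C–C bond is cut; the disconnection is the pair of C–O bonds (C3–O and C4–O) of an oxirane on the achiral p-quinol A7, itself one oxidative dearomatisation away from the phenol A6. An alkyl hydroperoxide under a chiral cinchona-derived quaternary ammonium phase-transfer catalyst would epoxidise one of the two enantiotopic enone double bonds of A7 syn to the C5 hydroxyl and give A8, making C5 stereogenic. A Wharton transposition of A8 would then give C2=C3 and C4–OH with O4 and O5 cis.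
- In its favour: the quaternary carbon never has to be created stereoselectively, only desymmetrised, and the enantioselectivity is catalytic. The route to the C2=C3/C4–OH/C5–OH half of the target is the shortest of all; on step economy for this half and on avoiding diazomethane it is better than the chosen plan.
- Against it here: the epoxidation of A7 must discriminate both between enantiotopic alkenes and between the faces syn and anti to the hydroxyl, under basic peroxide conditions. The second enone of A8 must survive the Wharton step, whose reagent also adds to enones. That enone must then be turned into the trans C1/C6 diacetate on what is by then a conjugated diene system, with regio- and face-selectivity unsecured. The C7 silyl ether must finally be exchanged for the benzoate.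
- Comparison: in the chosen plan every ring oxygen is placed by a stereospecific anti opening of an oxirane and only one selectivity (the face of the C5 carbonyl) is open. This alternative trades a lower step count for several unsecured selectivities.

Key step: step 9

Remarks on the design:
- The ring numbering of the first section is used for all intermediates.
- The C4 oxygen is carried through the key step as a 4-methoxybenzyl ether, preferred here to a silyl ether. It enters as the nucleophile that opens the second oxirane, so neither a selective mono-silylation nor a selective diacetylation of a tetrol is needed. The skeleton, the C1 and C6 acetates, the C5 carbonyl and the bonds made in the key step are unaffected by this choice.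
- Assumption: the lipase cleaves the diacetate enantiomer with (R)-configured carbinol carbons faster, as is usual for esters of secondary alcohols. If the preference is the opposite, the recovered (1R,4R,5S,6S)-diacetate is used in step 5 with hydroxide in methanol–THF, which cleaves the acetates and closes the oxiranes; the step count does not change.

## Route

Step 1
Reactants: 1 p-benzoquinone
Product: 2 (±)-trans-5,6-dibromocyclohex-2-ene-1,4-dione
Conditions: Br2 (1.0 equiv), CHCl3, 0 °C
Reagents that add atoms: bromine, BrBr
Why: Electrophilic anti addition of bromine to one quinone C=C through a bromonium ion gives the trans-dibromide; the remaining alkene, flanked by two carbonyls, is too electron-poor to react further at this temperature.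

Step 2
Reactants: 2 (±)-trans-5,6-dibromocyclohex-2-ene-1,4-dione
Product: 3 (±)-(1R*,4R*,5S*,6S*)-5,6-dibromocyclohex-2-ene-1,4-diol (all-trans)
Conditions: NaBH4, Et2O–H2O, 0 °C
Reagents that add atoms: none
Why: Borohydride 1,2-reduction of both carbonyls; with the bromines pseudo-axial, hydride approaches each carbonyl from the face not screened by the axial bromine on the β-carbon, so each hydroxyl ends trans to its vicinal bromine and the diol is all-trans and C2-symmetric.

Step 3
Reactants: 3 (±)-(1R*,4R*,5S*,6S*)-5,6-dibromocyclohex-2-ene-1,4-diol
Product: 4 (±)-(1R*,4R*,5S*,6S*)-5,6-dibromocyclohex-2-ene-1,4-diyl diacetate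
Conditions: Ac2O, pyridine, DMAP (cat.), CH2Cl2, 0 °C → rt
Reagents that add atoms: acetic anhydride, CC(=O)OC(C)=O
Why: Nucleophile-catalysed O-acylation of both secondary hydroxyls; no stereocentre is touched and pyridine is too weak a base to close the bromohydrins.

Step 4
Reactants: 4 (±)-(1R*,4R*,5S*,6S*)-5,6-dibromocyclohex-2-ene-1,4-diyl diacetate
Product: 5 (1R,4R,5S,6S)-5,6-dibromocyclohex-2-ene-1,4-diol
Conditions: lipase from porcine pancreas, phosphate buffer (pH 7)–toluene, rt, pH-stat to half conversion; chromatographic separation from the unreacted diacetate
Reagents that add atoms: none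
Why: Enzymatic kinetic resolution by enantioselective ester hydrolysis; the fitting enantiomer is cleaved at both carbinol esters, which should amplify the enantiomeric purity of the diol, while the mirror-image diacetate stays untouched.

Step 5
Reactants: 5 (1R,4R,5S,6S)-5,6-dibromocyclohex-2-ene-1,4-diol
Product: 6 (1R,2R,4R,7R)-3,8-dioxatricyclo[5.1.0.0^2,4]oct-5-ene (anti-benzene dioxide)
Conditions: KOH (powdered), THF, 4 Å MS, 0 °C → rt; handled in solution
Reagents that add atoms: none
Why: Twofold intramolecular Williamson etherification (3-exo-tet); each alkoxide is anti to its vicinal bromine, so C5 and C6 are inverted, C1 and C4 keep their configuration and the two oxiranes end on opposite faces.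

Step 6
Reactants: 6 anti-benzene dioxide
Product: 8 (1R,2R,3S,6R)-7-oxabicyclo[4.1.0]hept-4-ene-2,3-diyl diacetate, via epoxy hydroxy acetate 7 (not isolated)
Conditions: AcOH, NaOAc, 25 °C, stopped short of full conversion; evaporate; Ac2O, pyridine, DMAP (cat.), CH2Cl2, 0 °C
Reagents that add atoms: acetic acid, CC(=O)O; acetic anhydride, CC(=O)OC(C)=O
Why: Acid-promoted acetolysis of a vinyl oxirane at the allylic carbon with inversion (trans-diaxial opening) puts the C1 acetate trans to O6; the two oxiranes of 6 are homotopic, so mono-opening gives one compound and only over-reaction must be limited; acetylation of the freed C6 hydroxyl in the same flask fixes both acetates before any other hydroxyl exists.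

Step 7
Reactants: 8 (1R,2R,3S,6R)-7-oxabicyclo[4.1.0]hept-4-ene-2,3-diyl diacetate; 9 4-methoxybenzyl alcohol
Product: 10 (1S,4S,5R,6S)-5-hydroxy-4-[(4-methoxybenzyl)oxy]cyclohex-2-ene-1,6-diyl diacetate
Conditions: 9 (4 equiv), Yb(OTf)3 (10 mol %), CH2Cl2, 0 °C → rt
Reagents that add atoms: none
Why: Lewis-acid-catalysed alcoholysis of the remaining vinyl oxirane at allylic C4 with inversion sets C4 (ether oxygen trans to O5 and on the same face as the C6 acetate) and leaves O5 as the only free hydroxyl; the allylic C4–O bond is the one weakened on coordination, which should outrun participation of the C6 acetate at C5.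

Step 8
Reactants: 10 (1S,4S,5R,6S)-5-hydroxy-4-[(4-methoxybenzyl)oxy]cyclohex-2-ene-1,6-diyl diacetate
Product: 11 (1S,4S,6R)-4-[(4-methoxybenzyl)oxy]-5-oxocyclohex-2-ene-1,6-diyl diacetate
Conditions: Dess–Martin periodinane (1.5 equiv), CH2Cl2, 0 °C → rt; short silica plug; used at once
Reagents that add atoms: none
Why: Dess–Martin oxidation of the single secondary alcohol; a base-free oxidant is chosen because the product is a β-acetoxy ketone that would eliminate and aromatise with amine bases, and without base C4 and C6 are not epimerised.

Step 9
Reactants: 11 (1S,4S,6R)-4-[(4-methoxybenzyl)oxy]-5-oxocyclohex-2-ene-1,6-diyl diacetate; 12 N-methyl-N-nitroso-p-toluenesulfonamide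
Product: 14 (3S,4R,5S,8S)-8-[(4-methoxybenzyl)oxy]-1-oxaspiro[2.5]oct-6-ene-4,5-diyl diacetate, via diazomethane 13 (not isolated)
Conditions: 12, KOH, EtOH–H2O–Et2O, 65 °C, 13 co-distilled with Et2O (fire-polished glass, blast shield); ethereal 13 (excess) added to 11 in Et2O–MeOH, 0 °C; excess 13 purged with N2
Reagents that add atoms: none
Why: Base-induced fragmentation of 12 releases 13, whose nucleophilic carbon adds to the C5 carbonyl (made strongly electrophilic by the α-ether and α-acyloxy groups) to give a diazonium betaine, and the C5 alkoxide then displaces N2 from C7 to form C5–C7 and C7–O. The closest known reaction type is the diazomethane spiro-epoxidation of inososes and pyranosuloses. The one ring formed is the oxirane, closed 3-exo-tet by intramolecular SN2 at C7. The new stereocentre C5 is set by the substrate: in the half-chair with the C1, C4 and C6 substituents equatorial, C–C bond formation along the equatorial trajectory lets the carbonyl oxygen swing axial, away from the equatorial C4–O and C6–O dipoles, so C7 ends trans and O5 cis to both neighbours, the sense in which hydride and carbon nucleophiles add to uloses flanked by equatorial oxygens. Two selectivities are needed: face selectivity, secured by the two cis-disposed α-oxygens, and oxirane closure over 1,2-shift (ring enlargement to a cycloheptenone), favoured because the electron-poor α-carbons migrate poorly and the betaine collapses at 0 °C. The reagent is neutral, so the β-acetoxy ketone is not enolised and the C1 acetate is not eliminated.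

Step 10
Reactants: 14 (3S,4R,5S,8S)-8-[(4-methoxybenzyl)oxy]-1-oxaspiro[2.5]oct-6-ene-4,5-diyl diacetate; 15 benzoic acid
Product: 16 [(1S,2S,5S,6R)-5,6-diacetoxy-1-hydroxy-2-[(4-methoxybenzyl)oxy]cyclohex-3-en-1-yl]methyl benzoate
Conditions: 15 (3 equiv), PhCO2Cs (0.3 equiv), DMF, 60 °C
Reagents that add atoms: none
Why: Carboxylate SN2 opening of the 2,2-disubstituted oxirane at its methylene carbon C7; C5 is not attacked and keeps its configuration, and the excess acid protonates the tertiary alkoxide at once, which should suppress acetyl or benzoyl migration and regenerates the benzoate.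

Step 11
Reactants: 16 [(1S,2S,5S,6R)-5,6-diacetoxy-1-hydroxy-2-[(4-methoxybenzyl)oxy]cyclohex-3-en-1-yl]methyl benzoate
Product: 17 [(1S,2S,5S,6R)-5,6-diacetoxy-1,2-dihydroxycyclohex-3-en-1-yl]methyl benzoate (EANPDB:ANNO_00166)
Conditions: DDQ (1.5 equiv), CH2Cl2–pH 7 phosphate buffer (10:1), 0 °C → rt
Reagents that add atoms: none
Why: Oxidative cleavage of the 4-methoxybenzyl ether (hydride abstraction by DDQ, hydrolysis of the oxocarbenium ion by water); the medium is neutral, so esters should not migrate, and water keeps the neighbouring tertiary hydroxyl from trapping the cation as a benzylidene acetal.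

## Compound list

1 | p-benzoquinone | O=C1C=CC(=O)C=C1 | starting material
2 | (±)-trans-5,6-dibromocyclohex-2-ene-1,4-dione (racemate; 5S,6S enantiomer drawn) | O=C1C=CC(=O)[C@H](Br)[C@H]1Br | intermediate
3 | (±)-(1R*,4R*,5S*,6S*)-5,6-dibromocyclohex-2-ene-1,4-diol (racemate; 1R,4R,5S,6S enantiomer drawn) | O[C@@H]1C=C[C@@H](O)[C@H](Br)[C@H]1Br | intermediate
4 | (±)-(1R*,4R*,5S*,6S*)-5,6-dibromocyclohex-2-ene-1,4-diyl diacetate (racemate; 1R,4R,5S,6S enantiomer drawn) | CC(=O)O[C@@H]1C=C[C@@H](OC(C)=O)[C@H](Br)[C@H]1Br | intermediate
5 | (1R,4R,5S,6S)-5,6-dibromocyclohex-2-ene-1,4-diol | O[C@@H]1C=C[C@@H](O)[C@H](Br)[C@H]1Br | intermediate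
6 | (1R,2R,4R,7R)-3,8-dioxatricyclo[5.1.0.0^2,4]oct-5-ene (anti-benzene dioxide) | C1=C[C@H]2O[C@H]2[C@@H]3O[C@H]13 | intermediate
7 | (1S,2R,3S,6R)-2-hydroxy-7-oxabicyclo[4.1.0]hept-4-en-3-yl acetate | CC(=O)O[C@H]1C=C[C@H]2O[C@H]2[C@@H]1O | intermediate
8 | (1R,2R,3S,6R)-7-oxabicyclo[4.1.0]hept-4-ene-2,3-diyl diacetate | CC(=O)O[C@H]1C=C[C@H]2O[C@H]2[C@@H]1OC(C)=O | intermediate
9 | 4-methoxybenzyl alcohol | COc1ccc(CO)cc1 | starting material
10 | (1S,4S,5R,6S)-5-hydroxy-4-[(4-methoxybenzyl)oxy]cyclohex-2-ene-1,6-diyl diacetate | CC(=O)O[C@H]1C=C[C@H](OCc2ccc(OC)cc2)[C@@H](O)[C@@H]1OC(C)=O | intermediate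
11 | (1S,4S,6R)-4-[(4-methoxybenzyl)oxy]-5-oxocyclohex-2-ene-1,6-diyl diacetate (= (2R,3S,6S)-2,3-diacetoxy-6-(4-methoxybenzyloxy)cyclohex-4-en-1-one) | CC(=O)O[C@H]1C=C[C@H](OCc2ccc(OC)cc2)C(=O)[C@@H]1OC(C)=O | intermediate
12 | N-methyl-N-nitroso-p-toluenesulfonamide | Cc1ccc(cc1)S(=O)(=O)N(C)N=O | starting material
13 | diazomethane | C=[N+]=[N-] | intermediate
14 | (3S,4R,5S,8S)-8-[(4-methoxybenzyl)oxy]-1-oxaspiro[2.5]oct-6-ene-4,5-diyl diacetate | CC(=O)O[C@H]1C=C[C@H](OCc2ccc(OC)cc2)[C@@]3(CO3)[C@@H]1OC(C)=O | intermediate
15 | benzoic acid | O=C(O)c1ccccc1 | starting material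
16 | [(1S,2S,5S,6R)-5,6-diacetoxy-1-hydroxy-2-[(4-methoxybenzyl)oxy]cyclohex-3-en-1-yl]methyl benzoate | CC(=O)O[C@H]1C=C[C@H](OCc2ccc(OC)cc2)[C@@](O)(COC(=O)c2ccccc2)[C@@H]1OC(C)=O | intermediate
17 | [(1S,2S,5S,6R)-5,6-diacetoxy-1,2-dihydroxycyclohex-3-en-1-yl]methyl benzoate | CC(=O)O[C@H]1C=C[C@H](O)[C@@](O)(COC(=O)c2ccccc2)[C@@H]1OC(C)=O | target

## Step count and least certain steps

Total step count: 11. Longest linear sequence: 11 steps, from 1 to 17; compounds 9, 12 and 15 are commercial and enter in steps 7, 9 and 10.

**Step 9 (key step).** Three things may go wrong: ring enlargement through 1,2-shift in the betaine, approach along the axial trajectory (wrong configuration at C5), and loss of 11 by elimination and aromatisation before it reacts. Fallback, from 11 back to the route at 16: add a hydroxymethyl anion equivalent in place of a methylene donor. (Isopropoxydimethylsilyl)methylmagnesium chloride, precomplexed with CeCl3 in THF at −78 °C, should add to the C5 carbonyl with little enolisation and in the same equatorial sense. This gives the tertiary carbinol 5-hydroxy-5-{[isopropoxy(dimethyl)silyl]methyl}-4-[(4-methoxybenzyl)oxy]cyclohex-2-ene-1,6-diyl diacetate F1 (O5 cis to O4 and O6); ring enlargement is impossible in this manifold. Tamao–Fleming oxidation (H2O2, KF, KHCO3, THF–MeOH, 0 °C) would convert the C7–Si bond into C7–OH and give the diol 5-hydroxy-5-(hydroxymethyl)-4-[(4-methoxybenzyl)oxy]cyclohex-2-ene-1,6-diyl diacetate F2. Selective benzoylation of the primary hydroxyl (benzoyl chloride, 2,4,6-collidine, CH2Cl2, −40 °C) would give 16.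

**Step 6.** The second oxirane may open as well, since the two sites differ only statistically and by a modest inductive effect, and acetate may attack with allylic shift. Fallback, from 5 back to the route at 8: differentiate the two halves one stage earlier and make and open the oxiranes one at a time. Mono-silylation of 5 (TBSCl 1 equiv, imidazole, DMF; the hydroxyls are homotopic, and recovered 5 and bis-ether can be recycled) gives (1R,4R,5S,6S)-5,6-dibromo-4-(tert-butyldimethylsilyloxy)cyclohex-2-en-1-ol F3. KOH in THF then closes the only free bromohydrin to the bromo oxirane 2-bromo-3-(tert-butyldimethylsilyloxy)-7-oxabicyclo[4.1.0]hept-4-ene F4 (oxirane and bromine on one face, silyloxy group on the other). Acetolysis at allylic C1 (AcOH, NaOAc) gives the hydroxy acetate 5-bromo-4-(tert-butyldimethylsilyloxy)-6-hydroxycyclohex-2-en-1-yl acetate F5, which is acetylated in the same flask to 5-bromo-4-(tert-butyldimethylsilyloxy)cyclohex-2-ene-1,6-diyl diacetate F6. HF·pyridine frees O4 and gives the bromohydrin 5-bromo-4-hydroxycyclohex-2-ene-1,6-diyl diacetate F7 (O4 anti to Br5), and Ag2O in CH2Cl2 closes the second oxirane to 8.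

**Step 7.** The C6 acetate may participate at C5 (a cis-fused acetoxonium ion, then wrong configuration and acetyl scrambling), and 9 may self-condense under the Lewis acid. Fallback, from 6 back to the route at 10: reverse the order of the nucleophiles so that no ester ever sits next to an oxirane. Mono-opening of 6 with 9 (Yb(OTf)3, CH2Cl2) gives (1S,2R,3S,6R)-3-[(4-methoxybenzyl)oxy]-7-oxabicyclo[4.1.0]hept-4-en-2-ol F8. TBSOTf and 2,6-lutidine convert it into 2-(tert-butyldimethylsilyloxy)-3-[(4-methoxybenzyl)oxy]-7-oxabicyclo[4.1.0]hept-4-ene F9. Acetolysis of the second oxirane at its allylic carbon (AcOH, NaOAc) gives 6-hydroxy-4-[(4-methoxybenzyl)oxy]-5-(tert-butyldimethylsilyloxy)cyclohex-2-en-1-yl acetate F10, and Ac2O with pyridine gives 4-[(4-methoxybenzyl)oxy]-5-(tert-butyldimethylsilyloxy)cyclohex-2-ene-1,6-diyl diacetate F11. HF·pyridine removes the silyl group and gives 10.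

**Step 10.** An acyl group may shift to the transient tertiary alkoxide (acetyl from O6 or benzoyl from O7), and substitution at C7 next to a fully substituted carbon may be slow, leading to decomposition at the temperature needed. Fallback, from 14 back to the route at 17, same step count: take off the ether first and let the freed hydroxyl direct the opening. DDQ in wet CH2Cl2 gives the epoxy alcohol 8-hydroxy-1-oxaspiro[2.5]oct-6-ene-4,5-diyl diacetate F12 (oxirane oxygen cis to the C8 hydroxyl). Ti(OiPr)4-mediated opening of this 2,3-epoxy alcohol with 15 in CH2Cl2 delivers the benzoate to the terminal carbon C7 and gives 17 directly.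

## Further compounds

F1 | step 9 | 5-hydroxy-5-{[isopropoxy(dimethyl)silyl]methyl}-4-[(4-methoxybenzyl)oxy]cyclohex-2-ene-1,6-diyl diacetate (O5 cis to O4 and O6) | CC(=O)O[C@H]1C=C[C@H](OCc2ccc(OC)cc2)[C@@](O)(C[Si](C)(C)OC(C)C)[C@@H]1OC(C)=O
F2 | step 9 | 5-hydroxy-5-(hydroxymethyl)-4-[(4-methoxybenzyl)oxy]cyclohex-2-ene-1,6-diyl diacetate | CC(=O)O[C@H]1C=C[C@H](OCc2ccc(OC)cc2)[C@@](O)(CO)[C@@H]1OC(C)=O
F3 | step 6 | (1R,4R,5S,6S)-5,6-dibromo-4-(tert-butyldimethylsilyloxy)cyclohex-2-en-1-ol | O[C@@H]1C=C[C@@H](O[Si](C)(C)C(C)(C)C)[C@H](Br)[C@H]1Br
F4 | step 6 | 2-bromo-3-(tert-butyldimethylsilyloxy)-7-oxabicyclo[4.1.0]hept-4-ene (oxirane and bromine cis, silyloxy trans) | CC(C)(C)[Si](C)(C)O[C@@H]1C=C[C@H]2O[C@H]2[C@H]1Br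
F5 | step 6 | 5-bromo-4-(tert-butyldimethylsilyloxy)-6-hydroxycyclohex-2-en-1-yl acetate | CC(=O)O[C@H]1C=C[C@@H](O[Si](C)(C)C(C)(C)C)[C@H](Br)[C@@H]1O
F6 | step 6 | 5-bromo-4-(tert-butyldimethylsilyloxy)cyclohex-2-ene-1,6-diyl diacetate | CC(=O)O[C@H]1C=C[C@@H](O[Si](C)(C)C(C)(C)C)[C@H](Br)[C@@H]1OC(C)=O
F7 | step 6 | 5-bromo-4-hydroxycyclohex-2-ene-1,6-diyl diacetate (O4 anti to Br5) | CC(=O)O[C@H]1C=C[C@@H](O)[C@H](Br)[C@@H]1OC(C)=O
F8 | step 7 | (1S,2R,3S,6R)-3-[(4-methoxybenzyl)oxy]-7-oxabicyclo[4.1.0]hept-4-en-2-ol | COc1ccc(CO[C@H]2C=C[C@H]3O[C@H]3[C@@H]2O)cc1
F9 | step 7 | 2-(tert-butyldimethylsilyloxy)-3-[(4-methoxybenzyl)oxy]-7-oxabicyclo[4.1.0]hept-4-ene | COc1ccc(CO[C@H]2C=C[C@H]3O[C@H]3[C@@H]2O[Si](C)(C)C(C)(C)C)cc1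
F10 | step 7 | 6-hydroxy-4-[(4-methoxybenzyl)oxy]-5-(tert-butyldimethylsilyloxy)cyclohex-2-en-1-yl acetate | CC(=O)O[C@H]1C=C[C@H](OCc2ccc(OC)cc2)[C@@H](O[Si](C)(C)C(C)(C)C)[C@@H]1O
F11 | step 7 | 4-[(4-methoxybenzyl)oxy]-5-(tert-butyldimethylsilyloxy)cyclohex-2-ene-1,6-diyl diacetate | CC(=O)O[C@H]1C=C[C@H](OCc2ccc(OC)cc2)[C@@H](O[Si](C)(C)C(C)(C)C)[C@@H]1OC(C)=O
F12 | step 10 | 8-hydroxy-1-oxaspiro[2.5]oct-6-ene-4,5-diyl diacetate (oxirane oxygen cis to the C8 hydroxyl) | CC(=O)O[C@H]1C=C[C@H](O)[C@@]2(CO2)[C@@H]1OC(C)=O
A1 | alternative 1 | furfuryl benzoate | O=C(OCc1ccco1)c1ccccc1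
A2 | alternative 1 | 2-bromoacrolein | C=C(Br)C=O
A3 | alternative 1 | (2-bromo-2-formyl-7-oxabicyclo[2.2.1]hept-5-en-1-yl)methyl benzoate, exo-formyl | O=C(c3ccccc3)OC[C@@]12O[C@@H](C=C1)C[C@]2(Br)C=O
A4 | alternative 2 | (Z)-iodoalkene aldehyde with C4,C5-acetonide, C7 benzoate and C6 tert-butyldimethylsilyl ether | O=C[C@@H](O[Si](C)(C)C(C)(C)C)[C@@]1(COC(=O)c2ccccc2)OC(C)(C)O[C@H]1/C=C\I
A5 | alternative 2 | cyclohexenol with C4,C5-acetonide, C7 benzoate and C6 tert-butyldimethylsilyl ether | O[C@H]1C=C[C@@H]2OC(C)(C)O[C@]2(COC(=O)c3ccccc3)[C@@H]1O[Si](C)(C)C(C)(C)C
A6 | alternative 3 | 4-[(tert-butyldimethylsilyloxy)methyl]phenol | CC(C)(C)[Si](C)(C)OCc1ccc(O)cc1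
A7 | alternative 3 | 4-hydroxy-4-[(tert-butyldimethylsilyloxy)methyl]cyclohexa-2,5-dien-1-one | O=C1C=CC(O)(CO[Si](C)(C)C(C)(C)C)C=C1
A8 | alternative 3 | 2,3-epoxy-4-hydroxy-4-[(tert-butyldimethylsilyloxy)methyl]cyclohex-5-en-1-one, oxirane syn to hydroxyl | O=C1[C@@H]2O[C@@H]2[C@@](O)(CO[Si](C)(C)C(C)(C)C)C=C1
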